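**Retrosynthetic overview**
1. Target ⇐ β-face epoxidation of C12=C13, acetylation of C17-OH and α-methylenation of the cis-fused lactone 25 (lactone ring formed last).
2. Lactone 25 ⇐ tricyclic enone 21: C4-H by axial protonation, C3-H and C2-H delivered from the α face, then lactonisation.
3. Rings A and B (formed together) ⇐ intramolecular Pauson–Khand [2+2+1] cycloaddition of ring-C enyne 19, which also creates quaternary C9.
4. Ring C (formed first) ⇐ ring-closing metathesis; the C5/C6 pair ⇐ chair Ireland–Claisen [3,3] rearrangement of allylic ester 7.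
5. All chirality ⇐ (S)-glyceraldehyde acetonide (from L-ascorbic acid): its centre sets the carbinol of 5, which is transferred to C5/C6 and then erased.

Assumption: atoms are numbered as in the cyathane skeleton (ring A = C1, C2, C3, C4, C9; ring B = C4–C9; ring C = C5, C6, C14, C13, C12, C11, C10; C15 on C12, C16 on C6, C17 on C9; lactone C18 (α), C19 (C=O), C20 (=CH2)); β is the face of C17; 5-methylhex-5-enoic acid is taken as purchasable.

**Step 1**
Reactants: 2 pent-1-en-4-yne; 1 (S)-2,2-dimethyl-1,3-dioxolane-4-carbaldehyde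
Product: 5 (1R,2E)-1-[(4S)-2,2-dimethyl-1,3-dioxolan-4-yl]-3-methylhexa-2,5-dien-1-ol, via alkenylalane 3 (not isolated), via lithium alkenylaluminate 4 (not isolated)
Conditions: Me3Al, Cp2ZrCl2 (20 mol%), CH2Cl2, 0 °C→rt; MeLi, THF, −78 °C; then 1, −78→0 °C
Reagents that add atoms: trimethylaluminium, C[Al](C)C
Why: Negishi zirconium-catalysed syn-carboalumination gives the (E)-alkenylalane regiospecifically, and its ate complex adds to the α-alkoxy aldehyde under Felkin–Anh (non-chelation) control to give the anti (1R) carbinol (about 4:1, minor epimer removed by chromatography).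

**Step 2**
Reactants: 5 allylic alcohol; 6 5-methylhex-5-enoic acid
Product: 7 (1R,2E)-1-[(4S)-2,2-dimethyl-1,3-dioxolan-4-yl]-3-methylhexa-2,5-dien-1-yl 5-methylhex-5-enoate
Conditions: DCC, DMAP (cat.), CH2Cl2, 0 °C→rt
Reagents that add atoms: none
Why: Steglich esterification acylates the secondary allylic alcohol without touching any stereocentre.

**Step 3**
Reactants: 7 allylic ester
Product: 10 (2S,3R,4E)-5-[(4R)-2,2-dimethyl-1,3-dioxolan-4-yl]-3-methyl-2-(3-methylbut-3-en-1-yl)-3-(prop-2-en-1-yl)pent-4-en-1-ol, via silyl ketene acetal 8 (not isolated), via trimethylsilyl ester 9 (not isolated)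
Conditions: LDA, THF/DMPU 4:1, −78 °C; TMSCl; −78→50 °C; then LiAlH4, 0 °C
Reagents that add atoms: none
Why: Ireland–Claisen [3,3]-sigmatropic rearrangement through a chair with the dioxolanyl group equatorial and the enolate chain cis to O–Si (DMPU conditions) transfers the carbinol chirality to C5 and quaternary C6 (methyl axial, allyl equatorial); the silyl ester is reduced in the same pot.

**Step 4**
Reactants: 10 triene alcohol
Product: 11 [(1S,2R)-2-{(E)-2-[(4R)-2,2-dimethyl-1,3-dioxolan-4-yl]ethenyl}-2,5-dimethylcyclohept-4-en-1-yl]methanol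
Conditions: second-generation Grubbs catalyst (5 mol%), CH2Cl2, 40 °C
Reagents that add atoms: none
Why: Ring-closing metathesis of the allyl and 2-methylallyl termini closes ring C as the trisubstituted cycloheptene; the neopentyl internal alkene does not take part.

**Step 5**
Reactants: 11 diene alcohol
Product: 12 [(1S,2S)-2-{2-[(4R)-2,2-dimethyl-1,3-dioxolan-4-yl]ethyl}-2,5-dimethylcyclohept-4-en-1-yl]methanol
Conditions: TsNHNH2, NaOAc, DME/H2O, 85 °C
Reagents that add atoms: none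
Why: Diimide reduction saturates the 1,2-disubstituted C7=C8 alkene and leaves the much less reactive trisubstituted ring alkene.

**Step 6**
Reactants: 12 primary alcohol
Product: 13 (1S,2S)-2-{2-[(4R)-2,2-dimethyl-1,3-dioxolan-4-yl]ethyl}-2,5-dimethylcyclohept-4-ene-1-carbaldehyde
Conditions: Dess–Martin periodinane, NaHCO3, CH2Cl2, 0 °C→rt
Reagents that add atoms: none
Why: Buffered Dess–Martin oxidation gives the aldehyde without epimerising the hindered α-centre C5.

**Step 7**
Reactants: 13 aldehyde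
Product: 14 (4R)-4-{2-[(1S,7S)-7-ethynyl-1,4-dimethylcyclohept-3-en-1-yl]ethyl}-2,2-dimethyl-1,3-dioxolane
Conditions: TMSCHN2, LDA, THF, −78 °C→rt
Reagents that add atoms: (trimethylsilyl)diazomethane, C[Si](C)(C)C=[N+]=[N-]
Why: Colvin rearrangement (Peterson elimination, then 1,2-shift of the alkylidene carbene) homologates the aldehyde to the terminal alkyne at low temperature, so C5 keeps its configuration.

**Step 8**
Reactants: 14 acetonide
Product: 15 (2R)-4-[(1S,7S)-7-ethynyl-1,4-dimethylcyclohept-3-en-1-yl]butane-1,2-diol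
Conditions: AcOH/H2O 4:1, 40 °C
Reagents that add atoms: none
Why: Mild acid hydrolysis removes the isopropylidene acetal; alkyne and trisubstituted alkene are inert.

**Step 9**
Reactants: 15 diol
Product: 17 4-[(1S,7S)-7-ethynyl-1,4-dimethylcyclohept-3-en-1-yl]-1-hydroxybutan-2-one, via stannylene acetal 16 (not isolated)
Conditions: Bu2SnO, PhMe, reflux (−H2O); then NBS, CHCl3, rt
Reagents that add atoms: none
Why: Brominolysis of the dibutylstannylene acetal oxidises only the secondary hydroxyl of the terminal 1,2-diol, which erases the bought stereocentre after it has done its work.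

**Step 10**
Reactants: 17 hydroxy ketone
Product: 18 4-[(1S,7S)-7-ethynyl-1,4-dimethylcyclohept-3-en-1-yl]-2-methylidenebutan-1-ol
Conditions: Ph3PCH3Br, KOtBu (3 equiv), THF, 0 °C→rt
Reagents that add atoms: methyltriphenylphosphonium bromide, C[P+](c1ccccc1)(c1ccccc1)c1ccccc1.[Br-]
Why: Wittig methylenation of the ketone (excess ylide absorbs the OH and alkyne protons) installs C1 as the 1,1-disubstituted alkene.

**Step 11**
Reactants: 18 terminal alkyne
Product: 19 tert-butyl 4-{(1S,2S)-2-[3-(hydroxymethyl)but-3-en-1-yl]-2,5-dimethylcyclohept-4-en-1-yl}but-3-ynoate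
Conditions: N2CHCO2tBu, CuI (10 mol%), MeCN, rt
Reagents that add atoms: tert-butyl diazoacetate, CC(C)(C)OC(=O)C=[N+]=[N-]
Why: Copper-catalysed coupling of a terminal alkyne with a diazoester (via the copper acetylide) gives the 3-alkynoate under base-free conditions, which avoids allenoate formation.

**Step 12**
Reactants: 19 enyne
Product: 21 tricyclic enone (C2=O; C3=C4; C3-CH2CO2tBu; 9β-CH2OH; 6α-CH3; 5β-H; C12=C13), via dicobalt hexacarbonyl alkyne complex 20 (not isolated)
Conditions: Co2(CO)8 (1.1 equiv), CH2Cl2, rt; then NMO, 0 °C→rt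
Reagents that add atoms: dicobalt octacarbonyl (supplies C2=O), [Co].[Co].[C-]#[O+].[C-]#[O+].[C-]#[O+].[C-]#[O+].[C-]#[O+].[C-]#[O+].[C-]#[O+].[C-]#[O+]
Why: Intramolecular Pauson–Khand [2+2+1] cycloaddition closes rings B and A at once; ring B forms as a chair locked by the trans-fused ring C, and because C1 must lie in the plane of the new cyclopentenone, C17 is forced pseudo-axial on the face opposite the axial C16 methyl (9β).

**Step 13**
Reactants: 21 enone
Product: 23 trans-fused ketone (C2=O; 3α-H; 4α-H; 3β-CH2CO2tBu; 9β-CH2OH), via dilithium enolate 22 (not isolated)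
Conditions: Li, NH3(l)/THF, tBuOH (1 equiv), −78 °C; NH4Cl at −78 °C; crude used at once
Reagents that add atoms: none
Why: Dissolving-metal (Birch-type) enone reduction protonates the β-carbon C4 axially (α, trans-hydrindanone), and the enolate is then protonated kinetically at C3 from the α face because the β face is screened by the axial C17 group.

**Step 14**
Reactants: 23 ketone
Product: 25 cis-fused γ-lactone (2β-O; 3β-CH2; 9β-CH2OH; C12=C13), via hydroxy ester 24 (not isolated)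
Conditions: NaBH4, CeCl3·7H2O, MeOH, −40 °C; then TsOH·H2O (cat.), PhMe, 60 °C
Reagents that add atoms: none
Why: Hydride attacks C2 from the open α face to give the 2β-alcohol cis to the C3 side chain, and acid-catalysed lactonisation (loss of tert-butanol) locks C2 and C3.

**Step 15**
Reactants: 25 lactone
Product: 28 α-methylene lactone alcohol (C18=C20; 17-OH; C12=C13), via Mannich base 26 (not isolated), via trimethylammonium iodide 27 (not isolated)
Conditions: LDA (2.3 equiv), THF, −78 °C; CH2=NMe2+ I−, −78 °C→rt; then MeI, MeOH; then NaHCO3 (aq)/CH2Cl2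
Reagents that add atoms: Eschenmoser's salt, C=[N+](C)C.[I-]
Why: Mannich reaction of the lactone enolate followed by quaternisation and Hofmann-type elimination installs the exocyclic methylene; the free C17-OH is carried as its alkoxide.

**Step 16**
Reactants: 28 alcohol
Product: 29 17-acetate (C12=C13 alkene)
Conditions: Ac2O, pyridine, DMAP (cat.), CH2Cl2, 0 °C→rt
Reagents that add atoms: acetic anhydride, CC(=O)OC(C)=O
Why: DMAP-catalysed acylation of the neopentyl primary alcohol.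

**Step 17**
Reactants: 29 alkene
Product: 30 target CNP0149939.1
Conditions: mCPBA, NaHCO3, CH2Cl2, 0 °C
Reagents that add atoms: mCPBA, OOC(=O)c1cccc(Cl)c1
Why: Prilezhaev epoxidation takes the electron-rich trisubstituted C12=C13 (the conjugated methylene lactone is inert) from the β face, anti to the axial α-C16 methyl that overhangs C13/C14.

**Compound list**
1 | (S)-2,2-dimethyl-1,3-dioxolane-4-carbaldehyde ((S)-glyceraldehyde acetonide) | O=C[C@@H]1COC(C)(C)O1 | starting material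
2 | pent-1-en-4-yne | C=CCC#C | starting material
3 | dimethyl[(1E)-2-methylpenta-1,4-dien-1-yl]alumane | C[Al](C)/C=C(\C)CC=C | intermediate
4 | lithium trimethyl[(1E)-2-methylpenta-1,4-dien-1-yl]aluminate | [Li+].C[Al-](C)(C)/C=C(\C)CC=C | intermediate
5 | (1R,2E)-1-[(4S)-2,2-dimethyl-1,3-dioxolan-4-yl]-3-methylhexa-2,5-dien-1-ol | O[C@H](/C=C(\C)CC=C)[C@@H]1COC(C)(C)O1 | intermediate
6 | 5-methylhex-5-enoic acid | OC(=O)CCCC(C)=C | starting material
7 | (1R,2E)-1-[(4S)-2,2-dimethyl-1,3-dioxolan-4-yl]-3-methylhexa-2,5-dien-1-yl 5-methylhex-5-enoate | C=C(C)CCCC(=O)O[C@H](/C=C(\C)CC=C)[C@@H]1COC(C)(C)O1 | intermediate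
8 | trimethylsilyl ketene acetal of 7 (chain cis to OSiMe3) | C=C(C)CC/C=C(\O[Si](C)(C)C)O[C@H](/C=C(\C)CC=C)[C@@H]1COC(C)(C)O1 | intermediate
9 | trimethylsilyl (2S,3R,4E)-5-[(4R)-2,2-dimethyl-1,3-dioxolan-4-yl]-3-methyl-2-(3-methylbut-3-en-1-yl)-3-(prop-2-en-1-yl)pent-4-enoate | C[Si](C)(C)OC(=O)[C@@H](CCC(C)=C)[C@](C)(CC=C)/C=C/[C@@H]1COC(C)(C)O1 | intermediate
10 | (2S,3R,4E)-5-[(4R)-2,2-dimethyl-1,3-dioxolan-4-yl]-3-methyl-2-(3-methylbut-3-en-1-yl)-3-(prop-2-en-1-yl)pent-4-en-1-ol | OC[C@@H](CCC(C)=C)[C@](C)(CC=C)/C=C/[C@@H]1COC(C)(C)O1 | intermediate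
11 | [(1S,2R)-2-{(E)-2-[(4R)-2,2-dimethyl-1,3-dioxolan-4-yl]ethenyl}-2,5-dimethylcyclohept-4-en-1-yl]methanol | OC[C@H]1CCC(C)=CC[C@]1(C)/C=C/[C@@H]2COC(C)(C)O2 | intermediate
12 | [(1S,2S)-2-{2-[(4R)-2,2-dimethyl-1,3-dioxolan-4-yl]ethyl}-2,5-dimethylcyclohept-4-en-1-yl]methanol | OC[C@H]1CCC(C)=CC[C@]1(C)CC[C@@H]2COC(C)(C)O2 | intermediate
13 | (1S,2S)-2-{2-[(4R)-2,2-dimethyl-1,3-dioxolan-4-yl]ethyl}-2,5-dimethylcyclohept-4-ene-1-carbaldehyde | O=C[C@H]1CCC(C)=CC[C@]1(C)CC[C@@H]2COC(C)(C)O2 | intermediate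
14 | (4R)-4-{2-[(1S,7S)-7-ethynyl-1,4-dimethylcyclohept-3-en-1-yl]ethyl}-2,2-dimethyl-1,3-dioxolane | C#C[C@H]1CCC(C)=CC[C@]1(C)CC[C@@H]2COC(C)(C)O2 | intermediate
15 | (2R)-4-[(1S,7S)-7-ethynyl-1,4-dimethylcyclohept-3-en-1-yl]butane-1,2-diol | C#C[C@H]1CCC(C)=CC[C@]1(C)CC[C@@H](O)CO | intermediate
16 | dibutylstannylene acetal of 15 | C#C[C@H]1CCC(C)=CC[C@]1(C)CC[C@@H]2CO[Sn](CCCC)(CCCC)O2 | intermediate
17 | 4-[(1S,7S)-7-ethynyl-1,4-dimethylcyclohept-3-en-1-yl]-1-hydroxybutan-2-one | C#C[C@H]1CCC(C)=CC[C@]1(C)CCC(=O)CO | intermediate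
18 | 4-[(1S,7S)-7-ethynyl-1,4-dimethylcyclohept-3-en-1-yl]-2-methylidenebutan-1-ol | C#C[C@H]1CCC(C)=CC[C@]1(C)CCC(=C)CO | intermediate
19 | tert-butyl 4-{(1S,2S)-2-[3-(hydroxymethyl)but-3-en-1-yl]-2,5-dimethylcyclohept-4-en-1-yl}but-3-ynoate | CC(C)(C)OC(=O)CC#C[C@H]1CCC(C)=CC[C@]1(C)CCC(=C)CO | intermediate
20 | Co2(CO)6 complex of the alkyne of 19 (written as its components) | CC(C)(C)OC(=O)CC#C[C@H]1CCC(C)=CC[C@]1(C)CCC(=C)CO.[Co].[Co].[C-]#[O+].[C-]#[O+].[C-]#[O+].[C-]#[O+].[C-]#[O+].[C-]#[O+] | intermediate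
21 | tricyclic enone: C2 ketone, C3=C4, tert-butyl acetate chain on C3, 9β-CH2OH, 6α-CH3, 5β-H, C12=C13 | O=C1C[C@]2(CO)CC[C@@]3(C)CC=C(C)CC[C@@H]3C2=C1CC(=O)OC(C)(C)C | intermediate
22 | dilithium salt (C2 enolate and C17 alkoxide) of 23 | [Li+].[Li+].[O-]C1C[C@]2(C[O-])CC[C@@]3(C)CC=C(C)CC[C@@H]3[C@H]2C=1CC(=O)OC(C)(C)C | intermediate
23 | trans-fused C2 ketone: 3α-H, 4α-H, 3β-CH2CO2tBu, 9β-CH2OH | O=C1C[C@]2(CO)CC[C@@]3(C)CC=C(C)CC[C@@H]3[C@H]2[C@H]1CC(=O)OC(C)(C)C | intermediate
24 | 2β-hydroxy tert-butyl ester | O[C@H]1C[C@]2(CO)CC[C@@]3(C)CC=C(C)CC[C@@H]3[C@H]2[C@H]1CC(=O)OC(C)(C)C | intermediate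
25 | cis-fused γ-lactone: 2β-O, 3β-CH2, 9β-CH2OH, C12=C13 | C1C(=O)O[C@H]2C[C@]3(CO)CC[C@@]4(C)CC=C(C)CC[C@@H]4[C@H]3[C@@H]12 | intermediate
26 | α-(dimethylaminomethyl) lactone (C18 epimers) | CN(C)CC1C(=O)O[C@H]2C[C@]3(CO)CC[C@@]4(C)CC=C(C)CC[C@@H]4[C@H]3[C@@H]12 | intermediate
27 | α-(trimethylammoniomethyl) lactone iodide | C[N+](C)(C)CC1C(=O)O[C@H]2C[C@]3(CO)CC[C@@]4(C)CC=C(C)CC[C@@H]4[C@H]3[C@@H]12.[I-] | intermediate
28 | α-methylene lactone with free 17-OH and C12=C13 | C=C1C(=O)O[C@H]2C[C@]3(CO)CC[C@@]4(C)CC=C(C)CC[C@@H]4[C@H]3[C@@H]12 | intermediate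
29 | 17-acetate of 28 | C=C1C(=O)O[C@H]2C[C@]3(COC(C)=O)CC[C@@]4(C)CC=C(C)CC[C@@H]4[C@H]3[C@@H]12 | intermediate
30 | CNP0149939.1 (12β,13β-epoxide) | C=C1C(=O)O[C@H]2C[C@]3(COC(C)=O)CC[C@@]4(C)C[C@H]5O[C@@]5(C)CC[C@@H]4[C@H]3[C@@H]12 | target

**Totals:** 17 steps; longest linear sequence 17 steps (from 1 or 2).

**Three steps most likely to fail**

Step 12 (Pauson–Khand on a hindered 1,7-enyne with a 1,1-disubstituted alkene).

Step 13 (C3 is set by kinetic protonation and can epimerise before reduction). The fallback sets out from enone 21 and returns at lactone 25. Luche reduction (NaBH4, CeCl3·7H2O) gives the 2β-allylic alcohol F1, and TsOH closes it to the lactone with the C3=C4 double bond F2. DBU moves the double bond into conjugation with axial protonation at C4, giving the conjugated butenolide with 4α-H F3. Mg/MeOH conjugate reduction can then only give the cis-fused lactone 25.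

Step 17 (face selectivity of the epoxidation). The fallback sets out from alkene 29 and returns at target 30. If the peracid prefers the α face, NBS in aqueous DME forms the bromonium ion on that face and water opens it at C12 from the β face, giving the 13α-bromo-12β-hydroxy compound F4. K2CO3 in acetone then closes the β-epoxide 30.

**Further compounds**
F1 | step 13 | 2β-allylic alcohol from 21 | O[C@H]1C[C@]2(CO)CC[C@@]3(C)CC=C(C)CC[C@@H]3C2=C1CC(=O)OC(C)(C)C
F2 | step 13 | γ-lactone with C3=C4 double bond | C1C(=O)O[C@H]2C[C@]3(CO)CC[C@@]4(C)CC=C(C)CC[C@@H]4C3=C12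
F3 | step 13 | conjugated butenolide (C18=C3) with 4α-H | O=C1O[C@H]2C[C@]3(CO)CC[C@@]4(C)CC=C(C)CC[C@@H]4[C@H]3C2=C1
F4 | step 17 | 13α-bromo-12β-hydroxy compound from 29 | C=C1C(=O)O[C@H]2C[C@]3(COC(C)=O)CC[C@@]4(C)C[C@H](Br)[C@@](C)(O)CC[C@@H]4[C@H]3[C@@H]12
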